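If each molecule of target costs one molecule of coupling partner, then in a closed flask the target, counted in millimolar, stays at or below the partner charge. So the target should be read in millimolar and held against that charge.

in all of them: free catalyst 0.25 mM

| charge | substrate | coupling partner | remark | time |
|---|---|---|---|---|
| epsilon | 0.011 M | 5 mM | run made earlier |  |
| eta | 0.057 M | 5 mM | run made earlier |  |
| dusk | 0.010 M | 5.00 mM |  | 8.0 h |
| autumn | 0.020 M | 5.00 mM |  | 8.0 h |
| dawn | 0.040 M | 5.00 mM |  | 8.0 h |

| epsilon: time / h | epsilon: target / % | eta: time / h | eta: target / % |
|---|---|---|---|
| 0.667 | 4.2 | 0.667 | 1.5 |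
| 1.00 | 7.3 | 1.00 | 1.1 |
| 2.00 | 14.8 | 2.00 | 3.6 |
| 3.00 | 22.2 | 3.00 | 5.1 |
| 5.00 | 34.1 | 5.00 | 8.1 |
| 8.00 | 43.1 | 8.00 | 7.6 |

(readings scatter by 0.5 percentage points)

- the earlier runs were read with a standard deviation of 0.5 percentage points
- "hardly changes" means that all values lie within two and a half points (for a concentration: within two and a half percent of the largest)

- amount of target at the end, in percent of the substrate charged for dusk, autumn, dawn, in this order
- how that number moves from the first to the last of them (falls, then rises / hardly changes / falls all the way / rises all the way / rises, then falls)

Two chemists read these runs differently. The first holds a clock: the catalyst turns over at a steady rate r, whatever the substrate. Epsilon gives r = 0.803 mM h⁻¹ from its reading at 1.00 h. Eta, with 5.18 times the substrate, gives 0.969 mM h⁻¹ at 3.00 h, which is 1.21 times as much. Over 8.0 h the clock therefore promises 64.2 % in dusk, 32.1 % in autumn and 16.1 % in dawn.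

The second chemist follows one molecule of coupling partner to its end as target. Dividing the partner charge by the substrate charge gives 50.0 % for dusk, 25.0 % for autumn and 12.5 % for dawn. This ratio is her ceiling Y, the cap on target in percent of the substrate charged, with the coupling partner as limiting reagent, since its charge is smaller than the substrate charge. At rate r the partner charge lasts 6.23 h, less than the 8.0 h of the new runs, so she expects each flask to end close under its Y. The earlier runs stay under theirs: epsilon has Y = 45.5 % and read 43.1 % at 8.00 h, and eta has Y = 8.77 % and read 8.1 % at 5.00 h.

The clock keeps its own stretch, the early one. At 3.00 h in epsilon it gives 2.41 mM against 2.44 mM read, with the target at about half of the partner charge. At 8.00 h in epsilon it gives 6.42 mM against 4.74 mM read. My own reckoning stops at the ceilings and the direction: just under Y in each flask, falling from dusk to dawn.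

The forecast takes the second side and stands below the ceilings, at 46 %, 23.3 % and 11.5 %, a row that falls all the way, on the ground that “the coupling partner is limiting”.

The flask gives 46.5 %, 24.5 % and 12.4 %, a row that falls all the way.

    2 catalyst intermediate A → spent catalyst (k = 27.0 M⁻¹ min⁻¹)
    coupling partner + free catalyst → catalyst intermediate A (k = 75.0 M⁻¹ min⁻¹)
    catalyst intermediate C → by-product + catalyst intermediate D (k = 0.450 min⁻¹)
    catalyst intermediate D → free catalyst + target (k = 6.70 min⁻¹)
    catalyst intermediate B → catalyst intermediate C (k = 0.130 min⁻¹)
    substrate + catalyst intermediate A → catalyst intermediate B (k = 32.0 M⁻¹ min⁻¹)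

Dusk ends at 46.5 %, under its Y of 50.0 % and below the clock's 64.2 %, with 5.1 % of the coupling partner left. Dawn, the second flask to hold against its ceiling, ends at 12.4 % under 12.5 %, with 0.76 % of the partner left. The partner's fork lies at catalyst intermediate A, which substrate carries forward and which can also pair off into spent catalyst. At 2.73 h in dusk, substrate uses that intermediate 96 times as fast as the pairing does, so 99.0 % of what leaves it then goes on towards target.

The earlier runs and the new flask stem from a simulated flask for substances that don't exist; the scatter is artificial.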